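**Retrosynthetic overview**

- The plan rests on one feature: ring A (C1–C5, C10) and ring B (C5–C10) of the target, with the C8 ketone, methyl C14 on C10, methyl C15 on C4 and the three-carbon unit on C7, make up the germacrone skeleton lacking only the transannular C5–C10 bond.
- Ester disconnections come first: the C4 acetate (made last) and the C3 angelate lead back to a 3α,4α-diol. C7 is traced to thermodynamic protonation after dissolving-metal reduction of the C7=C11 enone, and the diol to the C3=C4 alkene by Woodward cis-hydroxylation on the α face.
- Key disconnection: the C5–C10 bond of cis-eudesma-3,7(11)-dien-8-one, leading to (1(10)E,4Z)-germacra-1(10),4,7(11)-trien-8-one. Rings A and B form together in this single step; no other step forms a ring.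
- The precursor comes from germacrone by sensitised E/Z photoisomerisation of the C4=C5 bond; angelic acid is the second starting material.

Key step: step 2

Assumption and convention: eudesmane numbering is used, β is the face of the C10 methyl (C14), and the target is read from its SMILES as 3α-angeloyloxy, 4α-acetoxy (C15 β), 5β-H (cis-fused), 7β-isopropyl, i.e. (3R,4S,5S,7R,10R). Which antipode of the chiral acid in step 2 leads to this series cannot be predicted, so the (S,S) form is written as a placeholder to be fixed by a first screen of both antipodes.

**Step 1**
Reactants: 1 germacrone, (1(10)E,4E)-germacra-1(10),4,7(11)-trien-8-one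
Product: 2 (1(10)E,4Z)-germacra-1(10),4,7(11)-trien-8-one
Conditions: hν (350 nm, Pyrex), acetophenone, degassed benzene, 10 °C, to the photostationary state; AgNO3-impregnated silica; other isomers re-irradiated
Reagents that add atoms: none
Why: Triplet-sensitised E/Z photoisomerisation, a known reaction of trisubstituted alkenes in medium-ring 1,5-dienes, should give a mixture of ring-alkene isomers from which the 4Z isomer is separated and the remainder recycled, while the isopropylidene enone is degenerate to isomerisation, no stereocentre is involved and the low temperature avoids Cope rearrangement.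

**Step 2**
Reactants: 2 (1(10)E,4Z)-germacra-1(10),4,7(11)-trien-8-one
Product: 3 (5S,10R)-eudesma-3,7(11)-dien-8-one (cis-fused; 5β-H and 10β-CH3)
Conditions: (S,S)-IDPi (confined BINOL-derived imidodiphosphorimidate, N-triflyl core, 5 mol%), CHCl3/HFIP, −40 °C
Reagents that add atoms: none
Why: Proposed new method: the confined acid protonates C1 of the 1(10) double bond while the C4–C5 π bond, held across the ring over C10 in the crossed conformer, attacks C10 (Markovnikov at both alkenes), and the imidodiphosphorimidate anion then removes H3 from the tertiary C4 cation to give the C3–C4 alkene and return the acid. The closest known reaction types are the Brønsted-acid-induced transannular cyclisation of germacrone to eudesmadienones and chiral-acid-catalysed enantioselective cation–olefin cyclisations. The single C5–C10 bond closes both six-membered rings at once, 6-endo with respect to ring A and 6-exo with respect to ring B for the C4–C5 π bond. The cis relation of C10 and C5 follows from the 4Z geometry, which places H5 on the same side as C14 in the chair-like crossed transition state (the E,E isomer gives trans), and the absolute sense must come from the chiral anion selecting one of the two rapidly interconverting mirror-image conformers of the achiral macrocycle. The step needs protonation at C1 and not C5, which is secured because only C1 protonation is assisted by transannular participation and leads to a bicyclic tertiary cation. It also needs loss of H3 and not H5 or H15, for which the anion is placed over C1–C3 after proton delivery, and an untouched cross-conjugated enone, which is a poorer π base than the ring alkenes.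

**Step 3**
Reactants: 3 (5S,10R)-eudesma-3,7(11)-dien-8-one
Product: 6 4α-acetoxy-3α-hydroxy-5βH-eudesm-7(11)-en-8-one, via 3β-iodo-4α-acetate 4 (not isolated), via α-face acetoxonium ion 5 (not isolated)
Conditions: AgOAc (2.2 equiv), iodine (1.05 equiv), AcOH, 20 °C, dark; then H2O in AcOH, 85 °C
Reagents that add atoms: silver acetate AgOAc, CC(=O)[O-].[Ag+]; water, O; iodine, [I][I] (kept only in intermediate 4)
Why: In this Woodward cis-hydroxylation, acetyl hypoiodite should add iodine to the convex β face of the C3–C4 alkene with trans-diaxial Markovnikov opening by acetate at tertiary C4, silver-assisted displacement of iodide by the neighbouring acetate then inverts C3 to the α-face acetoxonium ion, and water opens this through the orthoacid to the axial tertiary acetate and equatorial alcohol, so that both new C–O bonds at C3 and C4 lie on the α face while the electron-poor C7–C11 enone is left alone.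

**Step 4**
Reactants: 6 4α-acetoxy-3α-hydroxy-5βH-eudesm-7(11)-en-8-one
Product: 7 3α,4α-dihydroxy-5βH-eudesm-7(11)-en-8-one
Conditions: K2CO3 (0.2 equiv), MeOH, 0 to 20 °C
Reagents that add atoms: none
Why: Carbonate-catalysed transesterification (Zemplén-type methanolysis) should remove the acetate, whichever of the two cis oxygens carries it after any acyl migration, without touching the tetrasubstituted enone or any stereocentre.

**Step 5**
Reactants: 7 3α,4α-dihydroxy-5βH-eudesm-7(11)-en-8-one
Product: 9 3α,4α-dihydroxy-5βH,7αH-eudesman-8-one, via lithium enolate 8 (not isolated)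
Conditions: Li, NH3(l)/THF, t-BuOH (1 equiv), −78 °C; NH4Cl; then NaOMe (cat.), MeOH, 20 °C
Reagents that add atoms: lithium, [Li] (kept only in enolate 8; product 9 gains hydrogen only)
Why: Dissolving-metal (Birch-type) conjugate reduction of the enone gives the C7–C8 enolate after protonation of C11, and protonation followed by methoxide equilibration sets C7 under thermodynamic control, because with C14 and C15 both β the cis-decalin is held in the chair–chair form that avoids their syn-diaxial clash and in that form only the 7β-isopropyl group is equatorial (7α would be syn-diaxial to C4).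

**Step 6**
Reactants: 9 3α,4α-dihydroxy-5βH,7αH-eudesman-8-one; 10 angelic acid
Product: 12 3α-angeloyloxy-4α-hydroxy-5βH,7αH-eudesman-8-one, via mixed anhydride 11 (not isolated)
Conditions: 10, 2,4,6-Cl3C6H2COCl, Et3N, toluene, 20 °C; then 9, DMAP (cat.), 70 °C
Reagents that add atoms: 2,4,6-trichlorobenzoyl chloride, O=C(Cl)c1c(Cl)cc(Cl)cc1Cl (kept only in intermediate 11)
Why: Yamaguchi esterification through the mixed anhydride, conditions known to transfer the angeloyl group with little Z to E (tiglate) isomerisation, should acylate only the equatorial secondary 3α-hydroxyl because the axial tertiary 4α-hydroxyl is far less reactive, and no stereocentre changes.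

**Step 7**
Reactants: 12 3α-angeloyloxy-4α-hydroxy-5βH,7αH-eudesman-8-one
Product: 13 (3R,4S,5S,7R,10R)-4-acetoxy-3-angeloyloxy-eudesman-8-one (3α-angelate, 4α-acetate, 5β-H, 7β-isopropyl), the target CNP0322180.1
Conditions: Ac2O, TMSOTf (cat.), CH2Cl2, −20 °C
Reagents that add atoms: acetic anhydride, CC(=O)OC(C)=O
Why: TMSOTf-catalysed acetylation with acetic anhydride is a known way to esterify hindered tertiary alcohols quickly at low temperature, under which the angelate geometry, the ketone and the already thermodynamic C7 centre should survive.

**Compound list**

1 | germacrone, (1(10)E,4E)-germacra-1(10),4,7(11)-trien-8-one | C/C1=C\CC/C(C)=C/CC(=C(C)C)C(=O)C1 | starting material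
2 | (1(10)E,4Z)-germacra-1(10),4,7(11)-trien-8-one | C/C1=C\CC/C(C)=C\CC(=C(C)C)C(=O)C1 | intermediate
3 | (5S,10R)-eudesma-3,7(11)-dien-8-one (cis-fused, 5β-H, 10β-CH3) | C=1CC[C@]2(C)CC(=O)C(=C(C)C)C[C@@H]2C=1C | intermediate
4 | 4α-acetoxy-3β-iodo-5βH-eudesm-7(11)-en-8-one (formed in the flask) | I[C@H]1CC[C@]2(C)CC(=O)C(=C(C)C)C[C@@H]2[C@]1(C)OC(C)=O | intermediate
5 | 3α,4α-acetoxonium ion (2-methyl-1,3-dioxolan-2-ylium fused at C3–C4 on the α face) of 5βH-eudesm-7(11)-en-8-one, acetate salt (formed in the flask) | CC1=[O+][C@@H]2CC[C@]3(C)CC(=O)C(=C(C)C)C[C@@H]3[C@]2(C)O1.CC(=O)[O-] | intermediate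
6 | 4α-acetoxy-3α-hydroxy-5βH-eudesm-7(11)-en-8-one | O[C@@H]1CC[C@]2(C)CC(=O)C(=C(C)C)C[C@@H]2[C@]1(C)OC(C)=O | intermediate
7 | 3α,4α-dihydroxy-5βH-eudesm-7(11)-en-8-one | O[C@@H]1CC[C@]2(C)CC(=O)C(=C(C)C)C[C@@H]2[C@]1(C)O | intermediate
8 | lithium C7–C8 enolate of 3α,4α-dihydroxy-5βH-eudesman-8-one, hydroxyls drawn free (formed in the flask) | O[C@@H]1CC[C@]2(C)CC([O-])=C(C(C)C)C[C@@H]2[C@]1(C)O.[Li+] | intermediate
9 | 3α,4α-dihydroxy-5βH,7αH-eudesman-8-one (7β-isopropyl) | O[C@@H]1CC[C@]2(C)CC(=O)[C@@H](C(C)C)C[C@@H]2[C@]1(C)O | intermediate
10 | angelic acid, (Z)-2-methylbut-2-enoic acid | C/C=C(/C)C(=O)O | starting material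
11 | angelic 2,4,6-trichlorobenzoic anhydride (formed in the flask) | C/C=C(/C)C(=O)OC(=O)c1c(Cl)cc(Cl)cc1Cl | intermediate
12 | 3α-angeloyloxy-4α-hydroxy-5βH,7αH-eudesman-8-one | C/C=C(/C)C(=O)O[C@@H]1CC[C@]2(C)CC(=O)[C@@H](C(C)C)C[C@@H]2[C@]1(C)O | intermediate
13 | (3R,4S,5S,7R,10R)-4-acetoxy-3-angeloyloxy-eudesman-8-one, CNP0322180.1 | C/C=C(/C)C(=O)O[C@@H]1CC[C@]2(C)CC(=O)[C@@H](C(C)C)C[C@@H]2[C@]1(C)OC(C)=O | target

**Step count and risks**

Total step count: 7. Longest linear sequence: 7 steps (germacrone 1 to target 13); angelic acid 10 is used as bought.

Steps most likely to fail: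

1. Step 2 (the step that carries the proposed new method). The chiral anion may not distinguish the two mirror-image crossed conformers of 2, giving low enantioselectivity. The cation may also lose H15 or H5 instead of H3, or the product alkene may be reprotonated and drift to the tetrasubstituted C4–C5 isomer. The fallback uses known chemistry and sets out from 2: an achiral sulfonic acid (p-TsOH, CH2Cl2, 0 °C), the classical acid-induced transannular cyclisation of germacrone-type dienes, should give the racemic cis-dienone, that is 3 together with its enantiomer (5R,10S)-eudesma-3,7(11)-dien-8-one F1. The two would be separated by preparative chromatography on a polysaccharide chiral stationary phase, and 3 re-enters the route at step 3.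

2. Step 3. The iodonium formation and acetate opening may show poor or reversed facial selectivity; attack beginning on the α face would, after the inversion at C3, put both oxygens on the β face. The fallback sets out from 3: catalytic osmylation (K2OsO2(OH)4, NMO, acetone/H2O) is a concerted syn addition that leaves both oxygens on the face that is attacked, so it has the opposite stereochemical sense to the Woodward sequence. It should therefore give diol 7 directly in exactly the case in which step 3 fails. The route is rejoined at 7 and no compound outside the list is made (F0).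

3. Step 7. Acylation of the axial tertiary hydroxyl, which is syn-diaxial to C9, may be slow, allowing angeloyl migration from O3 to O4, Z to E isomerisation of the angelate, or enol acetate formation at C8. The fallback sets out from 9 and reverses the order of the two acylations, so that no tertiary alcohol has to be acylated. Trimethyl orthoacetate and PPTS in CH2Cl2 should give the cyclic orthoacetate F2. Its mild hydrolysis (80% aqueous AcOH, 20 °C) should collapse through the same kind of orthoacid as in step 3 to the axial tertiary acetate, 4α-acetoxy-3α-hydroxy-5βH,7αH-eudesman-8-one F3. Yamaguchi angeloylation of its secondary hydroxyl with 10 through 11 would then give 13, where the route is rejoined.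

**Further compounds**

F1 | step 2 | (5R,10S)-eudesma-3,7(11)-dien-8-one (enantiomer of 3) | C=1CC[C@@]2(C)CC(=O)C(=C(C)C)C[C@H]2C=1C
F0 | step 3 | none | none
F2 | step 7 | cyclic orthoacetate of 9 (2-methoxy-2-methyl-1,3-dioxolane fused at C3–C4 on the α face, mixture at the orthoester carbon) | COC1(C)O[C@@H]2CC[C@]3(C)CC(=O)[C@@H](C(C)C)C[C@@H]3[C@]2(C)O1
F3 | step 7 | 4α-acetoxy-3α-hydroxy-5βH,7αH-eudesman-8-one | O[C@@H]1CC[C@]2(C)CC(=O)[C@@H](C(C)C)C[C@@H]2[C@]1(C)OC(C)=O
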